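Time first: I have 30 h for this flask, and I want to know whether that is long against what the flask does.

starting material 2.9 M; gas phase 200 mM (held); protic impurity 0.0580 M; time 30 h

    starting material → side product (k1 = 0.00310 min⁻¹)
    gas phase ⇌ dissolved gas, rate k2*(csat - [dissolved gas]) (k2 = 0.0300 min⁻¹, csat = 200 mM)
    dissolved gas → decomposed reagent (k3 = 4.97 × 10⁻⁴ min⁻¹)
    starting material + dissolved gas → target (k4 = 0.154 M⁻¹ min⁻¹)
    starting material + protic impurity → quenched substrate (k5 = 0.00594 M⁻¹ min⁻¹)

- target at 30 h, in percent of the starting material charged
- concentration of dissolved gas in solution at 30 h, in percent of saturation

- at the start none of the gas is dissolved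
- run time (flask): 30 h

I write the balance of the dissolved gas, since saturation offers 200 mM against a charge of 2.9 M. Gas enters in proportion to its shortfall from saturation and leaves by decomposition and by capture on starting material. At the charge, capture runs at 0.447 min⁻¹, faster than the transfer coefficient 0.0300 min⁻¹. So near the charge the solution holds about 6.29 % of saturation, uptake is the rate-limiting step, and target forms at about the full delivery of 0.00600 M min⁻¹.

The side step starts at 0.00899 M min⁻¹, which is faster than delivery. The two are equal at delivery divided by the side constant, 1.94 M, the crossover concentration. Above it, by this reckoning, side product gains faster than target. Integrating gives target = crossover × ln[(crossover + charge)/crossover], which is 61.1 %, reached in about 4.92 h. That is shorter than the run.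

But capture does not stay ahead of transfer to the end. It falls to transfer plus decomposition at 0.198 M of starting material. Keeping that term adds this concentration to the crossover inside the logarithm: target = crossover × ln[(crossover + tail + charge)/(crossover + tail)]. That lowers my figure to 57.3 %.

The protic impurity is a second objection. Its charge is 2.00 % of the starting material, so it can take no more than that, and I commit to between 55.3 % and 57.3 %. Once capture has stopped, transfer stands against decomposition alone, which gives 98.4 % of saturation.

The forecast gives 56.3 % and 98.4 %, holding that “Dissolving gas is rate-limiting”.

This flask gives 55.5 % and 98.4 %. Quenched substrate stands at 1.81 % of the charge at 30.0 h. The neighbour flask, charged with 1.2 M of starting material, begins below the crossover. For it the same formula gives 72.0 %. The neighbour flask stands at 68.4 % of target.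

(All constants are those of an exercise; the rest is arithmetic.)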